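**Retrosynthetic overview**
- The central ring is not assembled by biaryl coupling. It is built de novo by a Moore–Liebeskind ring expansion (4π ring opening, then 6π ring closure) of a 4-alkenyl-4-benzoyloxycyclobutenone.
- That cascade places both aryl groups and all four oxygens at once, and the oxygens arrive differentiated (OBz, OtBu, free OH, OBn).
- The cyclobutenone comes from 1,2-addition of an α-aryl-β-benzyloxyvinyllithium to a squarate-derived 3-aryl-4-tert-butoxycyclobutenedione; the alkoxide is trapped as the first benzoate.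
- Endgame: cap the free OH as benzyl ether, swap OtBu for the second benzoate, remove four benzyl groups by hydrogenolysis.
- Ring order: the two outer aryl rings are bought; the four-membered ring is expanded to the central benzene ring last.

Assumption: the target SMILES has no stereocentre or stereogenic axis, so the target is achiral and no enantiocontrol is needed; racemic centres and C=C geometries in intermediates disappear before the target.

**Step 1**
Reactants: 1 1-(benzyloxy)-4-ethynylbenzene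
Product: 2 (Z)-1-(benzyloxy)-4-[2-(benzyloxy)ethenyl]benzene
Conditions: BnOH (2 equiv), CsOH·H2O (20 mol%), NMP, 90 °C
Reagents that add atoms: benzyl alcohol, OCc1ccccc1
Why: Base-catalysed anti-Markovnikov hydroalkoxylation of an arylacetylene, in which benzyl oxide adds to the terminal carbon and trans protonation of the benzylic vinyl anion gives the (Z)-enol ether (no stereocentre formed).

**Step 2**
Reactants: 2 (Z)-1-(benzyloxy)-4-[2-(benzyloxy)ethenyl]benzene
Product: 4 1-(benzyloxy)-4-[(Z)-2-(benzyloxy)-1-bromoethenyl]benzene, via dibromide 3 (not isolated)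
Conditions: Br2, CH2Cl2, –78 °C; then Et3N, –78 °C to rt
Reagents that add atoms: bromine, BrBr
Why: Bromination–dehydrobromination of an enol ether, in which the oxygen-bearing C–Br ionises to the oxocarbenium ion and the amine removes the acidic benzylic H, leaving bromine on the aryl-bearing carbon and cis to OBn, as in the standard preparations of (Z)-2-bromovinyl ethers and 5-bromo-3,4-dihydro-2H-pyran.

**Step 3**
Reactants: 5 1-(benzyloxy)-4-bromobenzene; 6 di-tert-butyl squarate (3,4-di-tert-butoxycyclobut-3-ene-1,2-dione)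
Product: 10 3-[4-(benzyloxy)phenyl]-4-tert-butoxycyclobut-3-ene-1,2-dione, via aryllithium 7 (not isolated), via lithium alkoxide 8 (not isolated), via trifluoroacetate 9 (not isolated)
Conditions: n-BuLi, THF, –78 °C; add to 6, THF, –78 °C; (CF3CO)2O, –78 °C; aq NaHCO3
Reagents that add atoms: none
Why: Liebeskind–Moore squarate protocol, in which Br–Li exchange and 1,2-addition to one squarate carbonyl are followed by trifluoroacetylation and ionisation of the carbinol with loss of one tert-butyl group as isobutene, transposing the carbonyl to give the 3-aryl-4-alkoxycyclobutenedione.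

**Step 4**
Reactants: 4 1-(benzyloxy)-4-[(Z)-2-(benzyloxy)-1-bromoethenyl]benzene; 10 3-[4-(benzyloxy)phenyl]-4-tert-butoxycyclobut-3-ene-1,2-dione
Product: 13 1-[(Z)-2-(benzyloxy)-1-[4-(benzyloxy)phenyl]ethenyl]-3-[4-(benzyloxy)phenyl]-2-tert-butoxy-4-oxocyclobut-2-en-1-yl benzoate (racemic), via vinyllithium 11 (not isolated), via lithium alkoxide 12 (not isolated)
Conditions: 4, t-BuLi (2 equiv), THF, –78 °C; add to 10, THF, –78 °C; BzCl, –78 to –20 °C
Reagents that add atoms: benzoyl chloride, O=C(Cl)c1ccccc1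
Why: Br–Li exchange with retention gives the O-chelated vinyllithium (Li cis to OBn, the isomer that resists β-elimination), which adds 1,2 to the more electrophilic carbonyl of 10 (the one next to C–OtBu, not the vinylogous-ester carbonyl), and in situ O-acylation of the tertiary alkoxide installs the first target benzoate; the new quaternary carbon is racemic and is destroyed in step 5.

**Step 5**
Reactants: 13 1-[(Z)-2-(benzyloxy)-1-[4-(benzyloxy)phenyl]ethenyl]-3-[4-(benzyloxy)phenyl]-2-tert-butoxy-4-oxocyclobut-2-en-1-yl benzoate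
Product: 17 4,4'',5',6'-tetrakis(benzyloxy)-3'-tert-butoxy-[1,1':4',1''-terphenyl]-2'-yl benzoate, via dienylketene 14 (not isolated), via cyclohexadienone 15 (not isolated), via phenol 16 (not isolated)
Conditions: PhMe, 110 °C; then BnBr, K2CO3, DMF, rt
Reagents that add atoms: benzyl bromide, BrCc1ccccc1
Why: Moore–Liebeskind ring expansion, in which conrotatory 4π opening (acyloxy outward, alkenyl inward; the unproductive ketene rotamer simply recloses) gives the dienylketene, 6π electrocyclisation and enolisation give the hexasubstituted phenol with every substituent at a fixed position, and the single free OH is then capped by Williamson benzylation.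

**Step 6**
Reactants: 17 4,4'',5',6'-tetrakis(benzyloxy)-3'-tert-butoxy-[1,1':4',1''-terphenyl]-2'-yl benzoate
Product: 19 4,4'',5',6'-tetrakis(benzyloxy)-[1,1':4',1''-terphenyl]-2',3'-diyl dibenzoate, via phenol 18 (not isolated)
Conditions: TFA, CH2Cl2, 0 °C; evaporate; BzCl, Et3N, DMAP (cat.), CH2Cl2, 0 °C to rt
Reagents that add atoms: benzoyl chloride, O=C(Cl)c1ccccc1
Why: Acidolysis of the aryl tert-butyl ether (loss of the tert-butyl cation as isobutene; benzyl ethers and the benzoate survive cold TFA) followed by DMAP-catalysed acylation, with any 1,2-acyl migration in 18 being harmless because both oxygens end as benzoates.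

**Step 7**
Reactants: 19 4,4'',5',6'-tetrakis(benzyloxy)-[1,1':4',1''-terphenyl]-2',3'-diyl dibenzoate
Product: 20 4,4'',5',6'-tetrahydroxy-[1,1':4',1''-terphenyl]-2',3'-diyl dibenzoate (CNP0216579.0)
Conditions: H2 (1 atm), 10% Pd/C, EtOAc–THF, rt
Reagents that add atoms: none
Why: Catalytic hydrogenolysis cleaves the four benzyl aryl ethers under neutral conditions that leave aryl benzoates intact, and the freed 5',6'-diol cannot accept a migrating benzoyl group because each ester is separated from it by an aryl-bearing carbon.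

**Compound list**
1 | 1-(benzyloxy)-4-ethynylbenzene | C#Cc1ccc(OCc2ccccc2)cc1 | starting material
2 | (Z)-1-(benzyloxy)-4-[2-(benzyloxy)ethenyl]benzene | O(/C=C\c1ccc(OCc2ccccc2)cc1)Cc1ccccc1 | intermediate
3 | 1-(benzyloxy)-4-[2-(benzyloxy)-1,2-dibromoethyl]benzene (diastereomer mixture) | BrC(c1ccc(OCc2ccccc2)cc1)C(Br)OCc1ccccc1 | intermediate
4 | 1-(benzyloxy)-4-[(Z)-2-(benzyloxy)-1-bromoethenyl]benzene | Br/C(=C\OCc1ccccc1)c1ccc(OCc2ccccc2)cc1 | intermediate
5 | 1-(benzyloxy)-4-bromobenzene | Brc1ccc(OCc2ccccc2)cc1 | starting material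
6 | di-tert-butyl squarate (3,4-di-tert-butoxycyclobut-3-ene-1,2-dione) | O=C1C(=O)C(OC(C)(C)C)=C1OC(C)(C)C | starting material
7 | [4-(benzyloxy)phenyl]lithium | [Li]c1ccc(OCc2ccccc2)cc1 | intermediate
8 | lithium 1-[4-(benzyloxy)phenyl]-2,3-di-tert-butoxy-4-oxocyclobut-2-en-1-olate (racemic) | [Li+].[O-]C1(c2ccc(OCc3ccccc3)cc2)C(OC(C)(C)C)=C(OC(C)(C)C)C1=O | intermediate
9 | 1-[4-(benzyloxy)phenyl]-2,3-di-tert-butoxy-4-oxocyclobut-2-en-1-yl trifluoroacetate (racemic) | O=C(OC1(c2ccc(OCc3ccccc3)cc2)C(OC(C)(C)C)=C(OC(C)(C)C)C1=O)C(F)(F)F | intermediate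
10 | 3-[4-(benzyloxy)phenyl]-4-tert-butoxycyclobut-3-ene-1,2-dione | O=C1C(=O)C(OC(C)(C)C)=C1c1ccc(OCc2ccccc2)cc1 | intermediate
11 | [(E)-2-(benzyloxy)-1-[4-(benzyloxy)phenyl]ethenyl]lithium (Li cis to OBn) | [Li]/C(=C\OCc1ccccc1)c1ccc(OCc2ccccc2)cc1 | intermediate
12 | lithium 1-[(Z)-2-(benzyloxy)-1-[4-(benzyloxy)phenyl]ethenyl]-3-[4-(benzyloxy)phenyl]-2-tert-butoxy-4-oxocyclobut-2-en-1-olate (racemic) | [Li+].[O-]C1(/C(=C\OCc2ccccc2)c2ccc(OCc3ccccc3)cc2)C(OC(C)(C)C)=C(c2ccc(OCc3ccccc3)cc2)C1=O | intermediate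
13 | 1-[(Z)-2-(benzyloxy)-1-[4-(benzyloxy)phenyl]ethenyl]-3-[4-(benzyloxy)phenyl]-2-tert-butoxy-4-oxocyclobut-2-en-1-yl benzoate (racemic) | O=C(OC1(/C(=C\OCc2ccccc2)c2ccc(OCc3ccccc3)cc2)C(OC(C)(C)C)=C(c2ccc(OCc3ccccc3)cc2)C1=O)c1ccccc1 | intermediate
14 | (3Z,5Z)-4-(benzoyloxy)-6-(benzyloxy)-2,5-bis[4-(benzyloxy)phenyl]-3-tert-butoxyhexa-1,3,5-trien-1-one | O=C=C(c1ccc(OCc2ccccc2)cc1)/C(OC(C)(C)C)=C(/OC(=O)c1ccccc1)\C(c1ccc(OCc2ccccc2)cc1)=C/OCc1ccccc1 | intermediate
15 | 4-(benzoyloxy)-6-(benzyloxy)-2,5-bis[4-(benzyloxy)phenyl]-3-tert-butoxycyclohexa-2,4-dien-1-one (racemic) | O=C1C(c2ccc(OCc3ccccc3)cc2)=C(OC(C)(C)C)C(OC(=O)c2ccccc2)=C(c2ccc(OCc3ccccc3)cc2)C1OCc1ccccc1 | intermediate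
16 | 4,4'',6'-tris(benzyloxy)-3'-tert-butoxy-5'-hydroxy-[1,1':4',1''-terphenyl]-2'-yl benzoate | Oc1c(-c2ccc(OCc3ccccc3)cc2)c(OC(C)(C)C)c(OC(=O)c2ccccc2)c(-c2ccc(OCc3ccccc3)cc2)c1OCc1ccccc1 | intermediate
17 | 4,4'',5',6'-tetrakis(benzyloxy)-3'-tert-butoxy-[1,1':4',1''-terphenyl]-2'-yl benzoate | c1ccccc1COc1c(-c2ccc(OCc3ccccc3)cc2)c(OC(C)(C)C)c(OC(=O)c2ccccc2)c(-c2ccc(OCc3ccccc3)cc2)c1OCc1ccccc1 | intermediate
18 | 4,4'',5',6'-tetrakis(benzyloxy)-3'-hydroxy-[1,1':4',1''-terphenyl]-2'-yl benzoate | c1ccccc1COc1c(-c2ccc(OCc3ccccc3)cc2)c(O)c(OC(=O)c2ccccc2)c(-c2ccc(OCc3ccccc3)cc2)c1OCc1ccccc1 | intermediate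
19 | 4,4'',5',6'-tetrakis(benzyloxy)-[1,1':4',1''-terphenyl]-2',3'-diyl dibenzoate | c1ccccc1COc1c(-c2ccc(OCc3ccccc3)cc2)c(OC(=O)c2ccccc2)c(OC(=O)c2ccccc2)c(-c2ccc(OCc3ccccc3)cc2)c1OCc1ccccc1 | intermediate
20 | 4,4'',5',6'-tetrahydroxy-[1,1':4',1''-terphenyl]-2',3'-diyl dibenzoate (CNP0216579.0, achiral) | O=C(Oc1c(OC(=O)c2ccccc2)c(-c2ccc(O)cc2)c(O)c(O)c1-c1ccc(O)cc1)c1ccccc1 | target

**Totals**
Total step count: 7. Longest linear sequence: 6 steps (steps 1, 2, 4, 5, 6, 7 from alkyne 1); the squarate branch (step 3) joins at step 4.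

**Three steps most likely to fail**

Step 4. The β-benzyloxy vinyllithium 11 can expel lithium benzyl oxide (giving back alkyne 1) or isomerise before it adds to 10. The fallback sets out from bromide 4 and dione 10 and uses no organolithium: CrCl2 (4 equiv), NiCl2 (2 mol%), DMF–THF, rt (Nozaki–Hiyama–Kishi coupling). The vinylchromium species formed by divalent chromium is non-basic, does not β-eliminate, and adds to the same ketone carbonyl. After aqueous work-up this gives 4-[(Z)-2-(benzyloxy)-1-[4-(benzyloxy)phenyl]ethenyl]-2-[4-(benzyloxy)phenyl]-3-tert-butoxy-4-hydroxycyclobut-2-en-1-one F1. Deprotonation of F1 with LiN(SiMe3)2 (THF, –78 °C) comes back to the route at lithium alkoxide 12, which is benzoylated to 13 as in step 4.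

Step 5. Benzoyloxy is only a modest outward-rotating donor, so ring opening of 13 may need temperatures at which the tert-butyl ether or the ester suffers, or the wrong ketene rotamer may be trapped by the ester. The fallback sets out from lithium alkoxide 12, which is quenched with t-BuMe2SiOTf instead of BzCl to give 4-[(Z)-2-(benzyloxy)-1-[4-(benzyloxy)phenyl]ethenyl]-2-[4-(benzyloxy)phenyl]-3-tert-butoxy-4-[(tert-butyldimethylsilyl)oxy]cyclobut-2-en-1-one F2. Silyloxy is the classical strong donor for this rearrangement, so F2 should ring-expand in PhMe at 80–110 °C to 4,4'',6'-tris(benzyloxy)-3'-tert-butoxy-2'-[(tert-butyldimethylsilyl)oxy]-[1,1':4',1''-terphenyl]-5'-ol F3. Benzylation (BnBr, K2CO3, DMF) gives 4,4'',5',6'-tetrakis(benzyloxy)-3'-tert-butoxy-2'-[(tert-butyldimethylsilyl)oxy]-1,1':4',1''-terphenyl F4. Desilylation (n-Bu4NF, THF, 0 °C) frees 4,4'',5',6'-tetrakis(benzyloxy)-3'-tert-butoxy-[1,1':4',1''-terphenyl]-2'-ol F5, and BzCl, Et3N, DMAP comes back to the route at 17. This costs two extra steps.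

Step 2. Both C–Br bonds of dibromide 3 are labile, elimination could go the wrong way, and free bromine may attack the electron-rich ring. The fallback sets out from enol ether 2 and replaces dibromination by alkoxybromination: NBS, BnOH, CH2Cl2, –40 °C gives 1-(benzyloxy)-4-[2,2-bis(benzyloxy)-1-bromoethyl]benzene F6, in which bromine can only sit on the benzylic carbon. Me3SiOTf, iPr2NEt, CH2Cl2, 0 °C (acetal-to-enol-ether elimination) then removes one benzyloxy group together with the benzylic H and comes back to the route at 4.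

**Further compounds**
F1 | step 4 | 4-[(Z)-2-(benzyloxy)-1-[4-(benzyloxy)phenyl]ethenyl]-2-[4-(benzyloxy)phenyl]-3-tert-butoxy-4-hydroxycyclobut-2-en-1-one (racemic) | O=C1C(c2ccc(OCc3ccccc3)cc2)=C(OC(C)(C)C)C1(O)/C(=C\OCc1ccccc1)c1ccc(OCc2ccccc2)cc1
F2 | step 5 | 4-[(Z)-2-(benzyloxy)-1-[4-(benzyloxy)phenyl]ethenyl]-2-[4-(benzyloxy)phenyl]-3-tert-butoxy-4-[(tert-butyldimethylsilyl)oxy]cyclobut-2-en-1-one (racemic) | O=C1C(c2ccc(OCc3ccccc3)cc2)=C(OC(C)(C)C)C1(O[Si](C)(C)C(C)(C)C)/C(=C\OCc1ccccc1)c1ccc(OCc2ccccc2)cc1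
F3 | step 5 | 4,4'',6'-tris(benzyloxy)-3'-tert-butoxy-2'-[(tert-butyldimethylsilyl)oxy]-[1,1':4',1''-terphenyl]-5'-ol | Oc1c(-c2ccc(OCc3ccccc3)cc2)c(OC(C)(C)C)c(O[Si](C)(C)C(C)(C)C)c(-c2ccc(OCc3ccccc3)cc2)c1OCc1ccccc1
F4 | step 5 | 4,4'',5',6'-tetrakis(benzyloxy)-3'-tert-butoxy-2'-[(tert-butyldimethylsilyl)oxy]-1,1':4',1''-terphenyl | c1ccccc1COc1c(-c2ccc(OCc3ccccc3)cc2)c(OC(C)(C)C)c(O[Si](C)(C)C(C)(C)C)c(-c2ccc(OCc3ccccc3)cc2)c1OCc1ccccc1
F5 | step 5 | 4,4'',5',6'-tetrakis(benzyloxy)-3'-tert-butoxy-[1,1':4',1''-terphenyl]-2'-ol | c1ccccc1COc1c(-c2ccc(OCc3ccccc3)cc2)c(OC(C)(C)C)c(O)c(-c2ccc(OCc3ccccc3)cc2)c1OCc1ccccc1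
F6 | step 2 | 1-(benzyloxy)-4-[2,2-bis(benzyloxy)-1-bromoethyl]benzene (racemic) | BrC(c1ccc(OCc2ccccc2)cc1)C(OCc1ccccc1)OCc1ccccc1
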